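The numbers in the tables stem from a simulated flask with made-up constants, and the scatter is random.

Watch the target in the first minutes, not at the end of the run.

| setting | beta | zeta | flask |
|---|---|---|---|
| substrate | 0.10 M | 0.10 M | 0.10 M |
| coupling partner | 0.060 M | 0.030 M | 0.0600 M |
| remark | the very flask that is asked about, followed so far | run made earlier |  |
| time |  |  | 8.0 h |

| run | time / h | target / % | isomer of the product / % | substrate / % |
|---|---|---|---|---|
| beta | 0.500 | 1 | 34 | 58 |
| beta | 1.00 | 1 | 44 | 50 |
| beta | 1.33 | 2 | 45 | 45 |
| beta | 2.00 | 4 | 46 | 43 |
| beta | 2.50 | 3 | 41 | 41 |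
| beta | 3.00 | 0 | 40 | 42 |
| zeta | 0.167 | 0 | 10 | 89 |
| zeta | 0.500 | 0 | 18 | 78 |
| zeta | 0.833 | 0 | 22 | 72 |
| zeta | 1.33 | 0 | 23 | 73 |
| zeta | 2.00 | 2 | 22 | 70 |
| zeta | 2.50 | 0 | 19 | 71 |
| zeta | 3.00 | 0 | 23 | 72 |

(each reading ± 1.5 percentage points)

- share of target in target plus isomer of the product at 1.0 min
- share of target in target plus isomer of the product at 8.0 h

- the numbers in the tables scatter with a standard deviation of 1.5 percentage points

How far does the coupling go? Beta holds less coupling partner than substrate, enough for 60.0% of the charge, and its substrate stops near 42%, so the coupling partner is the limiting reagent.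

How is the product divided? The late share, meaning target over target plus isomer with the beta and zeta readings summed, reads 3.25%, lower than an even split, the reference case in which neither product is favoured.

Does that share reach back to 1.0 min? The earliest reading, at 0.167 h in zeta, stands ten times later, so the readings cannot separate kinetic from thermodynamic control. The reckoning here therefore commits to the late share at 8.0 h and, for 1.0 min, to the even split with a wide range.

The forecast differs on the early share. It gives 2.5% (0% to 7%) and 4% (0% to 13%), holding that “the isomer is clearly the main product from the earliest points”.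

The flask gives 37.6% at 1.0 min and 1.29% at 8.0 h.

    intermediate → decomposed reagent (k = 0.00201 s⁻¹)
    intermediate ⇌ isomer of the product (K = 54.2, k = 0.0303 s⁻¹)
    intermediate ⇌ target (K = 0.751, k = 0.0811 s⁻¹)
    substrate + coupling partner → intermediate + by-product (k = 0.00769 M⁻¹ s⁻¹)

The rate constant for making target from intermediate is 2.68 times that for the loss of intermediate to isomer, while target returns to intermediate with a half-life of 0.11 min, short against 8.0 h. The late share of 3.25% again places the neighbour charged with 0.17 M of substrate far below an even split at 8.0 h, where that flask holds 1.29%, but not at 1.0 min, where it holds 37.5%.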